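The route rests on making the C16–O bond last, by 1,5-hydrogen transfer to an amidyl radical at C21. In one operation the key step turns the C16 methylene into the oxygenated stereocentre and closes a γ-lactone (O16, C16, C17, C20, C21). It exploits the quaternary C17 at the bridgehead of the oxepane/dioxolanone bicycle: the C21 nitrogen lies five atoms from C16–H, and C19, still a lactone carbonyl, offers no rival hydrogen. The precursor is the bridged 1,3-dioxolan-4-one (C17–O–C18–O–C19=O) on a sclareol-derived isocopalane, with C16H2 and a C21 primary amide that is installed only after the acylal bridge is closed, so that nitrogen cannot capture C18.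

Key step: step 18

Remark: atoms are numbered C1–C14 in rings A, B and C, C15–C16 for the chain on C14, C17 for the oxygenated quaternary carbon, C18 for the carbon on C13, C19 for the second acetal carbon and C20–C21 for the acetic acid arm; all tricyclic compounds keep 5α-H, 9α-H and 10β-methyl of sclareol, and lactols 31, 32 and 34 are taken as anomeric mixtures at the hemiacetal carbons.

Step 1
Reactants: 1 sclareol
Product: 3 8α-hydroxy-14,15-dinorlabdan-13-one, via (13R)-labdane-8α,13,14,15-tetraol 2 (not isolated)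
Conditions: OsO4 (2 mol%), NaIO4 (4 equiv), THF/H2O, 20 °C
Reagents that add atoms: none
Why: Lemieux–Johnson oxidation, in which dihydroxylation of the vinyl group gives a 13,14,15-triol that periodate cleaves twice to the C13 methyl ketone without touching a stereocentre of the decalin.

Step 2
Reactants: 3 8α-hydroxy-14,15-dinorlabdan-13-one
Product: 4 methyl (13E)-8α-hydroxylabd-13-en-15-oate
Conditions: (MeO)2P(O)CH2CO2Me, NaH (excess), THF, 0 → 65 °C; E isomer separated by chromatography
Reagents that add atoms: trimethyl phosphonoacetate, COC(=O)CP(=O)(OC)OC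
Why: Horner–Wadsworth–Emmons olefination of the methyl ketone, which should favour the E enoate with the ester anti to the long chain (the tertiary alkoxide is a spectator).

Step 3
Reactants: 4 methyl (13E)-8α-hydroxylabd-13-en-15-oate
Product: 5 methyl isocopal-12-en-15-oate (8β-methyl, 14α-H, ester C15 on C14, methyl C18 on C13)
Conditions: FSO3H (5 equiv), i-PrNO2, −78 °C; then Et3N
Reagents that add atoms: none
Why: superacid cationic cyclisation, in which the C8 cation from the tertiary alcohol is attacked by the enoate α-carbon C14 through a chair transition state (new C8–C14 bond equatorial, 8β-methyl axial, ester equatorial from the E alkene) and loss of H12 gives the 12-ene.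

Step 4
Reactants: 5 methyl isocopal-12-en-15-oate
Product: 6 isocopal-12-en-15-ol
Conditions: LiAlH4, THF, 0 → 20 °C
Reagents that add atoms: none
Why: hydride reduction of the ester to the primary alcohol under non-enolising conditions, so that C14 is not epimerised.

Step 5
Reactants: 6 isocopal-12-en-15-ol
Product: 7 isocopal-12-en-15-yl acetate
Conditions: Ac2O, pyridine, DMAP (cat.), CH2Cl2, 20 °C
Reagents that add atoms: acetic anhydride, CC(=O)OC(C)=O
Why: acylation of the primary alcohol, giving an O15 group that cannot lactonise onto an oxidised C18 in the next step.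

Step 6
Reactants: 7 isocopal-12-en-15-yl acetate
Product: 8 15-acetoxyisocopal-12-en-18-al (conjugated aldehyde C18 on C13)
Conditions: SeO2, 1,4-dioxane, 100 °C
Reagents that add atoms: selenium dioxide, O=[Se]=O
Why: Riley allylic oxidation (ene reaction, then [2,3]-shift) at the methyl group on the more substituted alkene carbon, carried on to the enal, with the ring methine C14 the poorer ene donor.

Step 7
Reactants: 8 15-acetoxyisocopal-12-en-18-al
Product: 10 15-acetoxyisocopalan-18-al (13β-H, CHO equatorial and trans to C15), via axial 13β-formyl epimer 9 (not isolated)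
Conditions: H2 (1 atm), 10% Pd/C, EtOAc, 20 °C; filter; then DBU, CH2Cl2, 20 °C
Reagents that add atoms: none
Why: catalytic hydrogenation should add to the enal C=C from the α face (the β face is screened by the axial 8β-methyl), and base epimerisation through the enolate then moves C18 to the equatorial α position, free of the 1,3-diaxial contact with that methyl, which sets C13.

Step 8
Reactants: 10 15-acetoxyisocopalan-18-al (13β-H)
Product: 12 18,18-dimethoxyisocopalan-15-ol, via 15-acetoxy dimethyl acetal 11 (not isolated)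
Conditions: HC(OMe)3, PPTS (cat.), MeOH, 20 °C; then K2CO3, 20 °C
Reagents that add atoms: trimethyl orthoformate, COC(OC)OC
Why: acid-catalysed acetalisation masks the C18 aldehyde as a base-stable dimethyl acetal, and methanolysis of the acetate in the same flask frees O15.

Step 9
Reactants: 12 18,18-dimethoxyisocopalan-15-ol
Product: 13 18,18-dimethoxyisocopalan-15-al
Conditions: Dess–Martin periodinane, pyridine, CH2Cl2, 0 → 20 °C
Reagents that add atoms: none
Why: Dess–Martin oxidation of the primary alcohol under buffered conditions that spare the acetal; the equatorial C14 aldehyde is the stable epimer.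

Step 10
Reactants: 13 18,18-dimethoxyisocopalan-15-al
Product: 14 vinyl acetal (14β-CH=CH2 as C15=C16, 13α-CH(OMe)2)
Conditions: Ph3PCH3Br, KN(SiMe3)2, THF, 0 °C; then 13, 0 → 20 °C
Reagents that add atoms: methyltriphenylphosphonium bromide, C[P+](c1ccccc1)(c1ccccc1)c1ccccc1.[Br-]
Why: Wittig methylenation of the aldehyde adds C16 as a terminal alkene carbon.

Step 11
Reactants: 14 vinyl acetal
Product: 16 C16 alcohol (14β-CH2CH2OH, 13α-CH(OMe)2), via B-alkyl-9-BBN adduct 15 (not isolated)
Conditions: 9-BBN, THF, 20 → 50 °C; then NaOH, H2O2, 0 → 20 °C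
Reagents that add atoms: hydrogen peroxide, OO
Why: anti-Markovnikov hydroboration–oxidation of the monosubstituted alkene places the oxygen on terminal C16.

Step 12
Reactants: 16 C16 alcohol
Product: 17 C16 triflate
Conditions: Tf2O, 2,6-lutidine, CH2Cl2, −78 °C; cold pentane filtration, used at once
Reagents that add atoms: trifluoromethanesulfonic anhydride, O=S(=O)(OS(=O)(=O)C(F)(F)F)C(F)(F)F
Why: O-sulfonylation of the unhindered primary alcohol gives an electrophile reactive enough for an enolate at −78 °C, and low temperature should prevent attack by the acetal oxygen.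

Step 13
Reactants: 18 (S)-malic acid; 19 pivalaldehyde
Product: 20 2-[(2S,4S)-2-tert-butyl-5-oxo-1,3-dioxolan-4-yl]acetic acid (cis)
Conditions: TsOH·H2O (cat.), H2SO4 (cat.), pentane, reflux with water separator; recrystallisation
Reagents that add atoms: none
Why: acid-catalysed acetalisation of the α-hydroxy acid unit gives the five-membered dioxolanone, and the cis isomer (tert-butyl and CH2CO2H on one face), favoured at equilibrium and purified by crystallisation, stores the malate configuration at the acetal carbon.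

Step 14
Reactants: 20 cis-dioxolanone acid; 17 C16 triflate
Product: 22 C17-alkylated dioxolanone acid (C16 chain trans to tert-butyl, CH2CO2H cis), via dilithium enolate carboxylate 21 (not isolated)
Conditions: LiN(SiMe3)2 (2.1 equiv), THF, −78 °C; then 17, THF/DMPU, −78 → −40 °C; then AcOH
Reagents that add atoms: none
Why: enolate alkylation with self-regeneration of the stereocentre, in which SN2 attack on the primary triflate occurs anti to the tert-butyl group and so creates quaternary C17 with net retention of the malate configuration.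

Step 15
Reactants: 22 C17-alkylated dioxolanone acid
Product: 23 (17S)-α-hydroxy diacid (C17 bears OH, CO2H as C19 and CH2CO2H; 13α-CH(OMe)2 intact)
Conditions: LiOH, THF/H2O, 0 → 20 °C; then 1 M HCl to pH 3, 0 °C
Reagents that add atoms: lithium hydroxide, [Li+].[OH-]
Why: saponification of the acylal releases pivalaldehyde and the tertiary α-hydroxy acid, while quaternary C17 cannot epimerise and the dimethyl acetal is stable to base.

Step 16
Reactants: 23 (17S)-α-hydroxy diacid
Product: 24 bridged dioxolanone acid (C17–O17–C18–O19–C19=O acylal, oxepane trans-fused to ring C, C21 CO2H)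
Conditions: BF3·OEt2, Et2O, −20 → 20 °C
Reagents that add atoms: none
Why: acid-promoted dioxolanone formation from an α-hydroxy acid and a dimethyl acetal, here intramolecular, in which O17 closes the seven-membered oxepane on C18 and the C19 carboxyl oxygen closes the five-membered ring (preferred over the six-membered acylal through C21, as with malic acid itself), with the C18 configuration dictated by the bridge between C17 and the equatorial C13 position.

Step 17
Reactants: 24 bridged dioxolanone acid
Product: 26 bridged dioxolanone primary amide (C16H2, C21 CONH2), via acyl imidazolide 25 (not isolated)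
Conditions: 1,1'-carbonyldiimidazole, THF, 20 °C; then NH3 (0.5 M in 1,4-dioxane), 0 °C
Reagents that add atoms: ammonia, N
Why: acyl imidazolide formation and ammonolysis at C21, with the acylal carbonyl C19 shielded by quaternary C17 during the short exposure to ammonia at 0 °C.

Step 18
Reactants: 26 bridged dioxolanone primary amide
Product: 30 bridged dioxolanone γ-lactone (C16–O–C21 lactone, O16 on the O17 face), via N-iodoamide 27 (not isolated), via C16 iodide 28 (not isolated), via iminolactone 29 (not isolated)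
Conditions: PhI(OAc)2 (2.5 equiv), I2 (1.2 equiv), CH2Cl2, visible light (tungsten lamp), 25 °C; then aq. Na2S2O3; then THF/H2O/AcOH, 20 °C
Reagents that add atoms: water, O
Why: PhI(OAc)2 and I2 generate acetyl hypoiodite, which N-iodinates the primary amide; light homolyses the N–I bond, the amidyl radical abstracts hydrogen from C16 through a six-membered transition state, the C16 radical is iodinated, and the amide oxygen displaces iodide to give an iminolactone that water hydrolyses to the lactone. The closest known reaction is the photolysis of N-iodoamides (a Hofmann–Löffler–Freytag-type 1,5-hydrogen transfer run under hypoiodite conditions), which converts primary amides into γ-lactones at unactivated methylene groups. The γ-lactone ring (O16, C16, C17, C20, C21) closes in the 5-exo-tet mode with inversion at the C16–I carbon. The new C16 stereocentre should be controlled by the ring fusion: iodine is expected on the open equatorial face of the C16 radical, away from the axial H14, so that the invertive closure places O16 axial, on the O17 side and cis to the C20 arm, the arrangement of a cis-fused five-membered ring on the bicycle. The step needs site selectivity for C16, secured because C17 is quaternary, C19 is a carbonyl without hydrogen and the acylal C18–H is one atom further away (seven-membered transition state), and it needs the radical pathway to outrun the 1,2-shift of the N-iodoamide, which the base-free photolytic conditions should favour.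

Step 19
Reactants: 30 bridged dioxolanone γ-lactone
Product: 31 bis-lactol (C19–OH and C21–OH hemiacetals)
Conditions: i-Bu2AlH (3 equiv), CH2Cl2, −78 °C; aq. potassium sodium tartrate
Reagents that add atoms: none
Why: hydride reduction of both lactone carbonyls to aluminium hemiacetals that are stable at −78 °C, so that no choice between the two carbonyls has to be made at this point.

Step 20
Reactants: 31 bis-lactol
Product: 32 C19 lactol γ-lactone
Conditions: TEMPO (10 mol%), PhI(OAc)2 (1.1 equiv), CH2Cl2, 0 → 20 °C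
Reagents that add atoms: none
Why: oxoammonium oxidation of a lactol to a lactone, expected at the unhindered γ-lactol C21 (next to CH2) and not at the C19 lactol, which is neopentylic and buried in the bicycle.

Step 21
Reactants: 32 C19 lactol γ-lactone
Product: 34 benzyl ester diol (16-OH, 19-OH lactol, C21 CO2Bn), via cesium carboxylate 33 (not isolated)
Conditions: CsOH·H2O (1.05 equiv), THF/H2O, 0 °C; concentrate; then BnBr, DMF, 0 → 20 °C
Reagents that add atoms: cesium hydroxide, [Cs+].[OH-]; benzyl bromide, BrCc1ccccc1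
Why: saponification of the γ-lactone and O-alkylation of the cesium carboxylate before the γ-hydroxy acid can relactonise, with one equivalent of base at 0 °C to keep the bridged lactol closed.

Step 22
Reactants: 34 benzyl ester diol
Product: 35 16,19-diacetate benzyl ester (19-OAc on the face away from the C13–C16 bridge, cis to C20)
Conditions: Ac2O, pyridine, DMAP (cat.), CH2Cl2, 20 °C
Reagents that add atoms: acetic anhydride, CC(=O)OC(C)=O
Why: DMAP-catalysed acylation of the hindered C16 hydroxyl and of the lactol, whose anomers interconvert under the basic conditions while the more exposed hydroxyl on the open face is acylated faster, which should set C19 as in the target.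

Step 23
Reactants: 35 16,19-diacetate benzyl ester
Product: 36 CNP0138244.2 (target)
Conditions: H2 (1 atm), 10% Pd/C, EtOAc, 20 °C
Reagents that add atoms: none
Why: hydrogenolysis of the benzyl ester under neutral conditions that leave both acetates and the bridged acetal untouched.

Compound list

1 | sclareol, (13R)-labd-14-ene-8α,13-diol | C=C[C@](C)(O)CC[C@H]1[C@](C)(O)CC[C@H]2C(C)(C)CCC[C@]12C | starting material
2 | (13R)-labdane-8α,13,14,15-tetraol (C14 epimers) | OCC(O)[C@](C)(O)CC[C@H]1[C@](C)(O)CC[C@H]2C(C)(C)CCC[C@]12C | intermediate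
3 | 8α-hydroxy-14,15-dinorlabdan-13-one | CC(=O)CC[C@H]1[C@](C)(O)CC[C@H]2C(C)(C)CCC[C@]12C | intermediate
4 | methyl (13E)-8α-hydroxylabd-13-en-15-oate | COC(=O)/C=C(\C)CC[C@H]1[C@](C)(O)CC[C@H]2C(C)(C)CCC[C@]12C | intermediate
5 | methyl isocopal-12-en-15-oate (8β-methyl, 14α-H) | COC(=O)[C@@H]1C(C)=CC[C@H]2[C@@]1(C)CC[C@H]1C(C)(C)CCC[C@]21C | intermediate
6 | isocopal-12-en-15-ol | OC[C@@H]1C(C)=CC[C@H]2[C@@]1(C)CC[C@H]1C(C)(C)CCC[C@]21C | intermediate
7 | isocopal-12-en-15-yl acetate | CC(=O)OC[C@@H]1C(C)=CC[C@H]2[C@@]1(C)CC[C@H]1C(C)(C)CCC[C@]21C | intermediate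
8 | 15-acetoxyisocopal-12-en-18-al | CC(=O)OC[C@@H]1C(C=O)=CC[C@H]2[C@@]1(C)CC[C@H]1C(C)(C)CCC[C@]21C | intermediate
9 | 15-acetoxyisocopalan-18-al, 13α-H epimer (CHO axial, β) | CC(=O)OC[C@@H]1[C@H](C=O)CC[C@H]2[C@@]1(C)CC[C@H]1C(C)(C)CCC[C@]21C | intermediate
10 | 15-acetoxyisocopalan-18-al, 13β-H (CHO equatorial, α) | CC(=O)OC[C@@H]1[C@@H](C=O)CC[C@H]2[C@@]1(C)CC[C@H]1C(C)(C)CCC[C@]21C | intermediate
11 | 15-acetoxy-18,18-dimethoxyisocopalane (13β-H) | CC(=O)OC[C@@H]1[C@@H](C(OC)OC)CC[C@H]2[C@@]1(C)CC[C@H]1C(C)(C)CCC[C@]21C | intermediate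
12 | 18,18-dimethoxyisocopalan-15-ol (13β-H, 14α-H) | OC[C@@H]1[C@@H](C(OC)OC)CC[C@H]2[C@@]1(C)CC[C@H]1C(C)(C)CCC[C@]21C | intermediate
13 | 18,18-dimethoxyisocopalan-15-al | O=C[C@@H]1[C@@H](C(OC)OC)CC[C@H]2[C@@]1(C)CC[C@H]1C(C)(C)CCC[C@]21C | intermediate
14 | vinyl acetal (14β-CH=CH2, 13α-CH(OMe)2) | C=C[C@@H]1[C@@H](C(OC)OC)CC[C@H]2[C@@]1(C)CC[C@H]1C(C)(C)CCC[C@]21C | intermediate
15 | B-(C16-alkyl)-9-borabicyclo[3.3.1]nonane adduct of 14 | C1CCC2CCCC1B2CC[C@@H]1[C@@H](C(OC)OC)CC[C@H]2[C@@]1(C)CC[C@H]1C(C)(C)CCC[C@]21C | intermediate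
16 | C16 alcohol (14β-CH2CH2OH, 13α-CH(OMe)2) | OCC[C@@H]1[C@@H](C(OC)OC)CC[C@H]2[C@@]1(C)CC[C@H]1C(C)(C)CCC[C@]21C | intermediate
17 | C16 triflate | O=S(=O)(OCC[C@@H]1[C@@H](C(OC)OC)CC[C@H]2[C@@]1(C)CC[C@H]1C(C)(C)CCC[C@]21C)C(F)(F)F | intermediate
18 | (S)-malic acid | O[C@H](C(=O)O)CC(=O)O | starting material
19 | pivalaldehyde | CC(C)(C)C=O | starting material
20 | 2-[(2S,4S)-2-tert-butyl-5-oxo-1,3-dioxolan-4-yl]acetic acid (cis) | O=C1O[C@@H](C(C)(C)C)O[C@H]1CC(=O)O | intermediate
21 | dilithium enolate carboxylate of 20 | [Li+].[Li+].[O-]C(=O)CC1=C([O-])O[C@@H](C(C)(C)C)O1 | intermediate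
22 | C17-alkylated dioxolanone acid (C16 chain trans to tert-butyl) | O=C1O[C@@H](C(C)(C)C)O[C@]1(CC(=O)O)CC[C@@H]1[C@@H](C(OC)OC)CC[C@H]2[C@@]1(C)CC[C@H]1C(C)(C)CCC[C@]21C | intermediate
23 | (17S)-α-hydroxy diacid with 13α-CH(OMe)2 | OC(=O)[C@@](O)(CC(=O)O)CC[C@@H]1[C@@H](C(OC)OC)CC[C@H]2[C@@]1(C)CC[C@H]1C(C)(C)CCC[C@]21C | intermediate
24 | bridged dioxolanone acid (C16H2, C21 CO2H) | O=C1O[C@H]2O[C@]1(CC(=O)O)CC[C@@H]1[C@@H]2CC[C@H]2[C@@]1(C)CC[C@H]1C(C)(C)CCC[C@]21C | intermediate
25 | C21 acyl imidazolide of 24 | O=C1O[C@H]2O[C@]1(CC(=O)n1ccnc1)CC[C@@H]1[C@@H]2CC[C@H]2[C@@]1(C)CC[C@H]1C(C)(C)CCC[C@]21C | intermediate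
26 | bridged dioxolanone primary amide (C16H2, C21 CONH2) | O=C1O[C@H]2O[C@]1(CC(N)=O)CC[C@@H]1[C@@H]2CC[C@H]2[C@@]1(C)CC[C@H]1C(C)(C)CCC[C@]21C | intermediate
27 | N-iodoamide of 26 | O=C1O[C@H]2O[C@]1(CC(=O)NI)CC[C@@H]1[C@@H]2CC[C@H]2[C@@]1(C)CC[C@H]1C(C)(C)CCC[C@]21C | intermediate
28 | C16 iodide (iodine equatorial, anti to the later C16–O bond) | O=C1O[C@H]2O[C@]1(CC(N)=O)[C@@H](I)C[C@@H]1[C@@H]2CC[C@H]2[C@@]1(C)CC[C@H]1C(C)(C)CCC[C@]21C | intermediate
29 | iminolactone (C21=NH, C16–O–C21) | O=C1O[C@H]2O[C@@]13CC(=N)O[C@@H]3C[C@@H]1[C@@H]2CC[C@H]2[C@@]1(C)CC[C@H]1C(C)(C)CCC[C@]21C | intermediate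
30 | bridged dioxolanone γ-lactone (C16–O–C21) | O=C1O[C@H]2O[C@@]13CC(=O)O[C@@H]3C[C@@H]1[C@@H]2CC[C@H]2[C@@]1(C)CC[C@H]1C(C)(C)CCC[C@]21C | intermediate
31 | bis-lactol (C19–OH, C21–OH) | OC1O[C@H]2O[C@@]13CC(O)O[C@@H]3C[C@@H]1[C@@H]2CC[C@H]2[C@@]1(C)CC[C@H]1C(C)(C)CCC[C@]21C | intermediate
32 | C19 lactol γ-lactone | OC1O[C@H]2O[C@@]13CC(=O)O[C@@H]3C[C@@H]1[C@@H]2CC[C@H]2[C@@]1(C)CC[C@H]1C(C)(C)CCC[C@]21C | intermediate
33 | cesium carboxylate (16-OH, 19-OH, C21 CO2Cs) | [Cs+].OC1O[C@H]2O[C@]1(CC(=O)[O-])[C@H](O)C[C@@H]1[C@@H]2CC[C@H]2[C@@]1(C)CC[C@H]1C(C)(C)CCC[C@]21C | intermediate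
34 | benzyl ester diol (16-OH, 19-OH lactol) | OC1O[C@H]2O[C@]1(CC(=O)OCc1ccccc1)[C@H](O)C[C@@H]1[C@@H]2CC[C@H]2[C@@]1(C)CC[C@H]1C(C)(C)CCC[C@]21C | intermediate
35 | 16,19-diacetate benzyl ester | CC(=O)O[C@H]1O[C@H]2O[C@]1(CC(=O)OCc1ccccc1)[C@H](OC(C)=O)C[C@@H]1[C@@H]2CC[C@H]2[C@@]1(C)CC[C@H]1C(C)(C)CCC[C@]21C | intermediate
36 | CNP0138244.2 (16,19-diacetoxy bridged acetal acid) | CC(=O)O[C@H]1O[C@H]2O[C@]1(CC(=O)O)[C@H](OC(C)=O)C[C@@H]1[C@@H]2CC[C@H]2[C@@]1(C)CC[C@H]1C(C)(C)CCC[C@]21C | target

Total step count: 23. Longest linear sequence: 22 steps (steps 1–12 and 14–23, from sclareol); step 13 is the side branch.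

Steps most likely to fail

Step 18. The N-iodoamide may be diverted into the 1,2-shift to an isocyanate. The invertive closure at the hindered C16 iodide may also be slow on the rigid bicycle, so that loss of HI or closure on the other face of C16 (poor facial selectivity) takes over. The fallback sets out from acid 24 and replaces the nitrogen radical by a carboxylate-directed iron-oxo C–H hydroxylation ([Fe(S,S-PDP)(MeCN)2](SbF6)2 as catalyst, H2O2, MeCN, 20 °C). This should oxidise the γ-methylene C16 with retention, without any iodide displacement, and lactonise in the same flask, coming back to the route at 30.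

Step 21. Hydroxide may open the bridged lactol of 32 to the hydroxy aldehyde, which can then fragment by a retro-aldol path, and the γ-hydroxy ester may relactonise before it is acylated. The fallback sets out from 32 and protects the lactol first: TBSOTf and 2,6-lutidine give the C19 tert-butyldimethylsilyl acetal F1. CsOH followed by BnBr gives the 16-hydroxy benzyl ester F2, and Ac2O with DMAP gives the 16-acetate F3. HF·pyridine then frees the 19-lactol 16-acetate F4, and Ac2O in pyridine comes back to the route at 35.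

Step 14. The dilithium enolate is thermally labile and may decompose with loss of pivalaldehyde, or be alkylated at the carboxylate oxygen, before C-alkylation is complete. The fallback sets out from triflate 17 and uses a monoanionic enolate with the acid masked as an allyl group. (2S,5S)-5-Allyl-2-tert-butyl-1,3-dioxolan-4-one F5 is made from (S)-2-hydroxypent-4-enoic acid and 19 under the conditions of step 13. Its enolate (LiN(i-Pr)2, THF, −78 °C) is alkylated by 17, anti to tert-butyl, to the C17 allyl dioxolanone F6. Ozonolysis (O3, then Me2S) gives the C21 aldehyde F7, and NaClO2 oxidation comes back to the route at 22.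

Further compounds

F0 | step 18 | none | none
F1 | step 21 | C19 tert-butyldimethylsilyl acetal of lactol lactone 32 | CC(C)(C)[Si](C)(C)OC1O[C@H]2O[C@@]13CC(=O)O[C@@H]3C[C@@H]1[C@@H]2CC[C@H]2[C@@]1(C)CC[C@H]1C(C)(C)CCC[C@]21C
F2 | step 21 | 16-hydroxy benzyl ester, C19 silyl acetal | CC(C)(C)[Si](C)(C)OC1O[C@H]2O[C@]1(CC(=O)OCc1ccccc1)[C@H](O)C[C@@H]1[C@@H]2CC[C@H]2[C@@]1(C)CC[C@H]1C(C)(C)CCC[C@]21C
F3 | step 21 | 16-acetate benzyl ester, C19 silyl acetal | CC(C)(C)[Si](C)(C)OC1O[C@H]2O[C@]1(CC(=O)OCc1ccccc1)[C@H](OC(C)=O)C[C@@H]1[C@@H]2CC[C@H]2[C@@]1(C)CC[C@H]1C(C)(C)CCC[C@]21C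
F4 | step 21 | 19-lactol 16-acetate benzyl ester | OC1O[C@H]2O[C@]1(CC(=O)OCc1ccccc1)[C@H](OC(C)=O)C[C@@H]1[C@@H]2CC[C@H]2[C@@]1(C)CC[C@H]1C(C)(C)CCC[C@]21C
F5 | step 14 | (2S,5S)-5-allyl-2-tert-butyl-1,3-dioxolan-4-one | O=C1O[C@@H](C(C)(C)C)O[C@H]1CC=C
F6 | step 14 | C17 allyl dioxolanone (C16 chain trans to tert-butyl) | O=C1O[C@@H](C(C)(C)C)O[C@]1(CC=C)CC[C@@H]1[C@@H](C(OC)OC)CC[C@H]2[C@@]1(C)CC[C@H]1C(C)(C)CCC[C@]21C
F7 | step 14 | C21 aldehyde from ozonolysis of F6 | O=C1O[C@@H](C(C)(C)C)O[C@]1(CC=O)CC[C@@H]1[C@@H](C(OC)OC)CC[C@H]2[C@@]1(C)CC[C@H]1C(C)(C)CCC[C@]21C
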